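**Retrosynthetic overview**

1. Target 14 comes from 13 by BCl3 cleavage of the carbonyl-chelated 5-O-methyl group; 13 comes from 12 by one hydrogenolysis that removes the C3 bromine and both benzyl ethers of ring B.
2. Feature: in ring C the C3 methine stands alone between C2 (which carries ring B) and the C4 carbonyl. Taking it out contracts the pyranone to the furanone of a 2-aryl-4,6-dimethoxybenzofuran-3-one, so 12 comes from silyl enol ether 8 plus one carbon from bromoform 9 (new bonds C2–C3 and C3–C4 of the chromone).
3. 8 comes from ketone 7 by O-silylation; 7 comes from benzofuranone 6 and aryl bromide 5 by palladium-catalysed α-arylation (bond C2–C1').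
4. 5 comes from 2,3-dimethoxyphenol 1 through para-quinone 2, reductive benzylation to 4 and bromination.
5. Ring order: rings A and B and the furanone ring are bought; ring C is formed last, by enlarging the five-membered ring in step 6.

Key step: step 6

Remark: 1, 6 and 9 are taken as commercial. The target has no stereocenter; the stereocenters that appear on the way (C2 of 7, the two ring-fusion carbons of 10) are racemic and are erased again.

**Step 1**
Reactants: 1 2,3-dimethoxyphenol
Product: 2 2,3-dimethoxy-1,4-benzoquinone
Conditions: (KSO3)2NO (2.2 equiv), KH2PO4, H2O/acetone, 0 °C → rt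
Reagents that add atoms: potassium nitrosodisulfonate, [K+].[K+].[O]N(S(=O)(=O)[O-])S(=O)(=O)[O-]
Why: Teuber oxidation, in which one nitrosodisulfonate radical abstracts the phenolic hydrogen and a second delivers oxygen to the unsubstituted carbon para to the hydroxyl, so the para-quinone should form.

**Step 2**
Reactants: 2 2,3-dimethoxy-1,4-benzoquinone
Product: 4 1,4-bis(benzyloxy)-2,3-dimethoxybenzene, via 2,3-dimethoxyhydroquinone 3 (not isolated)
Conditions: Na2S2O4, Bu4NBr, THF/H2O, rt, Ar; then aq KOH, BnBr (3 equiv), rt
Reagents that add atoms: benzyl bromide, BrCc1ccccc1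
Why: Reductive alkylation of a quinone, in which dithionite gives the hydroquinone and its bis-phenoxide is O-benzylated at once under phase-transfer Williamson conditions, so the air-sensitive diol is never handled.

**Step 3**
Reactants: 4 1,4-bis(benzyloxy)-2,3-dimethoxybenzene
Product: 5 1,4-bis(benzyloxy)-5-bromo-2,3-dimethoxybenzene (2,5-bis(benzyloxy)-3,4-dimethoxyphenyl bromide)
Conditions: NBS (1.0 equiv), MeCN, 0 °C → rt, dark
Reagents that add atoms: N-bromosuccinimide, O=C1CCC(=O)N1Br
Why: Electrophilic aromatic bromination of a tetra-alkoxybenzene in a polar solvent; the two free ring positions are equivalent by symmetry and the first bromine slows a second substitution, so one equivalent should stop at the monobromide.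

**Step 4**
Reactants: 6 4,6-dimethoxybenzofuran-3(2H)-one; 5 1,4-bis(benzyloxy)-5-bromo-2,3-dimethoxybenzene
Product: 7 2-[2,5-bis(benzyloxy)-3,4-dimethoxyphenyl]-4,6-dimethoxybenzofuran-3(2H)-one (racemic at C2)
Conditions: Pd2(dba)3 (2.5 mol %), XPhos (6 mol %), NaOtBu (2.2 equiv), toluene, 80 °C, Ar; then degassed aq NH4Cl
Reagents that add atoms: none
Why: Palladium-catalysed ketone α-arylation (Buchwald–Hartwig type), in which the fully formed sodium enolate of 6 (full deprotonation also suppresses self-aldol) is arylated through an arylpalladium bromide made from zerovalent palladium and the bulky biaryl phosphine drives C–C reductive elimination; the ortho-benzyloxy group and the more stabilised product enolate should prevent a second arylation, and the new C2 stereocenter is racemic and is erased by enolisation in step 5.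

**Step 5**
Reactants: 7 2-[2,5-bis(benzyloxy)-3,4-dimethoxyphenyl]-4,6-dimethoxybenzofuran-3(2H)-one
Product: 8 2-[2,5-bis(benzyloxy)-3,4-dimethoxyphenyl]-3-(tert-butyldimethylsilyloxy)-4,6-dimethoxybenzofuran
Conditions: TBSOTf, Et3N, CH2Cl2, 0 °C, Ar; chromatography on Et3N-deactivated silica
Reagents that add atoms: tert-butyldimethylsilyl trifluoromethanesulfonate, CC(C)(C)[Si](C)(C)OS(=O)(=O)C(F)(F)F
Why: Silyl enol ether formation from a readily enolised aryl ketone; the enol is a 3-hydroxybenzofuran, so O-silylation with the silyl triflate and an amine base is favoured over C-silylation and gives the aromatic furan.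

**Step 6**
Reactants: 8 2-[2,5-bis(benzyloxy)-3,4-dimethoxyphenyl]-3-(tert-butyldimethylsilyloxy)-4,6-dimethoxybenzofuran; 9 bromoform
Product: 12 2-[2,5-bis(benzyloxy)-3,4-dimethoxyphenyl]-3-bromo-5,7-dimethoxychromen-4-one, via dibromocyclopropane adduct 10 (not isolated), via 3-bromo-4-silyloxyflavylium bromide 11 (not isolated)
Conditions: CHBr3 (3 equiv), KOtBu (3 equiv, added in portions), toluene/hexane, −30 °C → rt
Reagents that add atoms: bromoform 9, BrC(Br)Br
Why: Proposed new method: dibromocarbene, formed by α-elimination from bromoform, adds as an electrophile in a [2+1] cycloaddition to the furan C2=C3 bond of 8, which carries two oxygen donors (O1 and the silyloxy group) and is the least aromatic and most nucleophilic π bond present; the cis-fused dibromocyclopropane 10 then opens by disrotatory two-electron electrocyclic cleavage of the shared C2–C3 bond as the endo bromide leaves (a gem-dibromide always offers one), giving the flavylium ion 11, from whose 4-oxygen bromide removes the silyl group to release the 3-bromochromone 12. The closest known reactions are the dihalocarbene one-carbon homologation of cyclic silyl enol ethers to 2-halo enones, the ring expansion of indene–dihalocarbene adducts to 2-halonaphthalenes and the Ciamician–Dennstedt carbon insertion into indoles; none has been applied to a 2-aryl-3-silyloxybenzofuran to make a flavone. Ring C is not closed by a cyclisation but arises by enlargement of the furan ring, the carbene carbon becoming C3 and forming the new C2–C3 and C3–C4 bonds, with the aromatic pyrylium-type cation as driving force. No stereocenter remains, because the two ring-fusion centers of 10 become sp2. The step needs chemoselectivity for the enol ether over the alkoxyarenes and benzylic C–H bonds, which the doubly oxygen-donated C2=C3 bond and the reluctance of dibromocarbene to insert into C–H bonds should secure; it also needs the base to spare the silyl ether and the product, which slow addition of KOtBu to 8 and excess bromoform at low temperature should ensure.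

**Step 7**
Reactants: 12 2-[2,5-bis(benzyloxy)-3,4-dimethoxyphenyl]-3-bromo-5,7-dimethoxychromen-4-one
Product: 13 2-(2,5-dihydroxy-3,4-dimethoxyphenyl)-5,7-dimethoxychromen-4-one
Conditions: H2 (1 atm), 10% Pd/C, NaOAc (1.5 equiv), EtOAc/MeOH, rt; filtration under Ar, crude used directly
Reagents that add atoms: none
Why: Heterogeneous catalytic hydrogenolysis, in which Pd/C under H2 cleaves the two aryl benzyl ethers and hydrodebrominates the C3–Br bond of the α-bromo enone (NaOAc takes up the HBr), while the chromone C2=C3 bond, part of a vinylogous ester in a pseudo-aromatic ring, should survive at one atmosphere and room temperature.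

**Step 8**
Reactants: 13 2-(2,5-dihydroxy-3,4-dimethoxyphenyl)-5,7-dimethoxychromen-4-one
Product: 14 2-(2,5-dihydroxy-3,4-dimethoxyphenyl)-5-hydroxy-7-methoxychromen-4-one (target)
Conditions: BCl3 (1 M in CH2Cl2, 5 equiv), CH2Cl2, −78 → 0 °C; then MeOH, aq Na2S2O4 wash, Ar
Reagents that add atoms: none
Why: Chelation-controlled aryl methyl ether cleavage, in which BCl3 bridges the C4 carbonyl and the peri 5-methoxy oxygen in a six-membered chelate and chloride removes that methyl as MeCl, whereas the 7-, 3'- and 4'-methoxy groups have no carbonyl partner and should be kept at or below 0 °C.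

**Compound list**

1 | 2,3-dimethoxyphenol | COc1cccc(O)c1OC | starting material
2 | 2,3-dimethoxy-1,4-benzoquinone | COC1=C(OC)C(=O)C=CC1=O | intermediate
3 | 2,3-dimethoxyhydroquinone (2,3-dimethoxybenzene-1,4-diol) | COc1c(O)ccc(O)c1OC | intermediate (not isolated)
4 | 1,4-bis(benzyloxy)-2,3-dimethoxybenzene | COc1c(OCc2ccccc2)ccc(OCc2ccccc2)c1OC | intermediate
5 | 1,4-bis(benzyloxy)-5-bromo-2,3-dimethoxybenzene | COc1c(OCc2ccccc2)cc(Br)c(OCc2ccccc2)c1OC | intermediate
6 | 4,6-dimethoxybenzofuran-3(2H)-one | COc1cc(OC)c2c(c1)OCC2=O | starting material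
7 | 2-[2,5-bis(benzyloxy)-3,4-dimethoxyphenyl]-4,6-dimethoxybenzofuran-3(2H)-one, racemic | COc1cc(OC)c2c(c1)OC(c1cc(OCc3ccccc3)c(OC)c(OC)c1OCc1ccccc1)C2=O | intermediate
8 | 2-[2,5-bis(benzyloxy)-3,4-dimethoxyphenyl]-3-(tert-butyldimethylsilyloxy)-4,6-dimethoxybenzofuran | COc1cc(OC)c2c(O[Si](C)(C)C(C)(C)C)c(-c3cc(OCc4ccccc4)c(OC)c(OC)c3OCc5ccccc5)oc2c1 | intermediate
9 | bromoform | BrC(Br)Br | starting material
10 | 1a-[2,5-bis(benzyloxy)-3,4-dimethoxyphenyl]-1,1-dibromo-6b-(tert-butyldimethylsilyloxy)-4,6-dimethoxy-1a,6b-dihydro-1H-cyclopropa[b][1]benzofuran, racemic, cis-fused | COc1cc(OC)c2c(c1)OC1(c3cc(OCc4ccccc4)c(OC)c(OC)c3OCc3ccccc3)C(Br)(Br)C21O[Si](C)(C)C(C)(C)C | intermediate (not isolated)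
11 | 2-[2,5-bis(benzyloxy)-3,4-dimethoxyphenyl]-3-bromo-4-(tert-butyldimethylsilyloxy)-5,7-dimethoxychromenylium bromide | COc1cc(OC)c2c(O[Si](C)(C)C(C)(C)C)c(Br)c(-c3cc(OCc4ccccc4)c(OC)c(OC)c3OCc5ccccc5)[o+]c2c1.[Br-] | intermediate (not isolated)
12 | 2-[2,5-bis(benzyloxy)-3,4-dimethoxyphenyl]-3-bromo-5,7-dimethoxychromen-4-one | COc1cc(OC)c2c(=O)c(Br)c(-c3cc(OCc4ccccc4)c(OC)c(OC)c3OCc5ccccc5)oc2c1 | intermediate
13 | 2-(2,5-dihydroxy-3,4-dimethoxyphenyl)-5,7-dimethoxychromen-4-one | COc1cc(OC)c2c(=O)cc(-c3cc(O)c(OC)c(OC)c3O)oc2c1 | intermediate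
14 | 2-(2,5-dihydroxy-3,4-dimethoxyphenyl)-5-hydroxy-7-methoxychromen-4-one (CNP0170944.0) | COc1cc(O)c2c(=O)cc(-c3cc(O)c(OC)c(OC)c3O)oc2c1 | target

**Step count**

Total steps: 8. Longest linear sequence: 8 steps (1 → 2 → 4 → 5 → 7 → 8 → 12 → 13 → 14); benzofuranone 6 and bromoform 9 enter as purchased materials.

**Steps most likely to fail**

1. Step 6 (proposed new method). The carbene may add too slowly to the crowded, tetrasubstituted C2=C3 bond, so that tert-butoxide strips the silyl group first. The cyclopropane may also fail to open, or alkoxide may add to C2 of the bromochromone and open ring C. Fallback by known flavone chemistry, setting out from 5 and returning at 13: bromine–lithium exchange on 5 (n-BuLi, THF, −78 °C) and formylation with DMF would give 2,5-bis(benzyloxy)-3,4-dimethoxybenzaldehyde F1. Claisen–Schmidt condensation of F1 with commercial 2'-hydroxy-4',6'-dimethoxyacetophenone (KOH, EtOH, rt) would give (E)-3-[2,5-bis(benzyloxy)-3,4-dimethoxyphenyl]-1-(2-hydroxy-4,6-dimethoxyphenyl)prop-2-en-1-one F2. Oxidative cyclisation with I2 (cat.) in DMSO at 120 °C would give 2-[2,5-bis(benzyloxy)-3,4-dimethoxyphenyl]-5,7-dimethoxychromen-4-one F3, and hydrogenolysis (H2, Pd/C, EtOAc/MeOH) of its two benzyl ethers would give 13, after which step 8 follows.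

2. Step 4. The benzofuranone enolate may self-condense or the electron-rich, ortho-substituted bromide may undergo oxidative addition too slowly, and the product enolate may be oxidised by traces of air. Fallback that forms the C2–C1' bond on the aromatic furan instead, setting out from 6 and returning at 8: silylation of 6 (TBSOTf, Et3N, CH2Cl2, 0 °C) would give 3-(tert-butyldimethylsilyloxy)-4,6-dimethoxybenzofuran F4. Lithiation at C2 (n-BuLi, THF, −78 °C), transmetalation with ZnCl2 and Negishi coupling with 5 (Pd2(dba)3, SPhos, THF, 60 °C) would then give 8 directly.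

3. Step 8. Boron bound to the free 2'- and 5'-hydroxyls may chelate and cleave the neighbouring ring-B methyl ethers, and the methoxyhydroquinone may be oxidised to the quinone during work-up. Fallback that demethylates while the hydroquinone is still masked and ends with a reductive step, setting out from 12 and returning at 14: MgI2·OEt2 (toluene/THF, 60 °C), which cleaves only the carbonyl-chelated ether and spares benzyl ethers that have no carbonyl neighbour, would give 2-[2,5-bis(benzyloxy)-3,4-dimethoxyphenyl]-3-bromo-5-hydroxy-7-methoxychromen-4-one F5. Hydrogenolysis (H2, Pd/C, NaOAc, EtOAc/MeOH) would then remove bromine and both benzyl groups to give 14.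

**Further compounds**

F1 | step 6 | 2,5-bis(benzyloxy)-3,4-dimethoxybenzaldehyde | COc1c(OCc2ccccc2)cc(C=O)c(OCc2ccccc2)c1OC
F2 | step 6 | (E)-3-[2,5-bis(benzyloxy)-3,4-dimethoxyphenyl]-1-(2-hydroxy-4,6-dimethoxyphenyl)prop-2-en-1-one | COc1cc(O)c(C(=O)/C=C/c2cc(OCc3ccccc3)c(OC)c(OC)c2OCc2ccccc2)c(OC)c1
F3 | step 6 | 2-[2,5-bis(benzyloxy)-3,4-dimethoxyphenyl]-5,7-dimethoxychromen-4-one | COc1cc(OC)c2c(=O)cc(-c3cc(OCc4ccccc4)c(OC)c(OC)c3OCc5ccccc5)oc2c1
F4 | step 4 | 3-(tert-butyldimethylsilyloxy)-4,6-dimethoxybenzofuran | COc1cc(OC)c2c(O[Si](C)(C)C(C)(C)C)coc2c1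
F5 | step 8 | 2-[2,5-bis(benzyloxy)-3,4-dimethoxyphenyl]-3-bromo-5-hydroxy-7-methoxychromen-4-one | COc1cc(O)c2c(=O)c(Br)c(-c3cc(OCc4ccccc4)c(OC)c(OC)c3OCc5ccccc5)oc2c1
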